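## Structural features

Gentiside K is a single benzene ring (ring A) with three substituents in a row: a carboxylate ester at C1 and free hydroxyl groups at C2 and C3, while C4, C5 and C6 carry hydrogen. The ester oxygen is bound to the terminal methylene of an unbranched, saturated C24 chain (tetracosyl). There is no stereocentre and no alkene geometry. The fragile parts are the catechol, which is oxidised to the ortho-quinone by air (fastest under base) and binds metals, and the alkyl ester, which must not be exchanged or hydrolysed when the phenols are unmasked. The difficulty is regiochemistry and handling, not complexity: three adjacent substituents must be placed without isomers, and every intermediate carrying the C24 chain is a waxy, poorly soluble solid that is hard to separate from the free C24 alcohol. The key step uses the row C1(CO2R)–C2(O)–C3(O) beside the bare C4–C5–C6 edge. C1, C6, C5 and C4 map onto C3, C4, C5 and C6 of a 2-pyranone that already bears the ester, and C2 and C3 with both oxygens map onto an alkene oxygenated at both carbons, so ring A and its full substitution pattern arise in one cycloaddition–decarboxylation–elimination sequence.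

## Logic of the disconnections

**8 to 7.** The two phenolic O–H bonds of 8 are traced back to O–Si bonds. The skeleton is unchanged; the gain is that the catechol stays masked until the last operation by groups that arrive with the two-carbon partner and cost no step to install. The forward demand is a cleavage that leaves the alkyl ester and the electron-rich ring alone: dilute aqueous acid, no alcohol, no base, no air.

**7 to 3 and 4.** Ring A of 7 is cut at C1–C2 and C3–C4, and the lactone bridge lost in the forward direction is restored between C1 and C4. This gives 3, which holds C1, C6, C5, C4 and the complete ester, and 4, which holds C2, C3 and both oxygens. The forward step passes through 5 and 6.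
- Gain: the three contiguous substituents follow from the connectivity of two simple partners, and the arene oxidation level is reached by decarboxylation and loss of one silyloxy group, with no redox step.
- Demand: 3 must act as an electron-poor diene and 4 as an electron-rich 2π partner under purely thermal conditions; ring closure must outrun silyl transfer; 3 must be free of 2, because any hydroxyl group destroys 4.
- Correction (a): the orientation of addition is biased by polarity (CH terminus of 4 to C6 of 3), but it is not needed for the constitution of 7. Both carbons of 4 carry oxygen and both oxygens are kept, so either orientation loses one silyloxy group across the same C2–C3 bond and gives the same 2,3-dioxygenated benzoate. Orientation affects only the rate.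
- Correction (b): only the C2 oxygen is adjacent to the ester-bearing carbon; the C3 oxygen is one position further.

**3 to 1 and 2.** The acyl C–O bond of the exocyclic ester of 3 is cut. Cutting here, and not inside the pyranone ring, saves C24 chain: building the ring on a bis-ester made from two molecules of 2 would use two chains per ring, expel one again on lactonisation, and carry waxy intermediates through three steps. Alkoxy exchange on the ready-made ring of 1 uses one chain in one step. The demand is a neutral, non-nucleophilic exchange, because C6 and the lactone carbonyl of 1 and 3 are attacked by alkoxides and amines, and full consumption of 2.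

## Other disconnections considered

**Alternative 1:** The cut is the C4=C5 bond of a non-aromatic six-membered precursor of ring A. The acyclic β-keto ester A1 (tetracosyl 2-allyl-4-[(tert-butyldimethylsilyl)oxy]-3-oxohex-5-enoate) would undergo ring-closing metathesis of its two terminal alkenes with second-generation Grubbs catalyst RuCl2(=CHPh)(PCy3)(H2IMes). The product would be cyclohexenone A2 (tetracosyl 3-[(tert-butyldimethylsilyl)oxy]-2-oxocyclohex-4-ene-1-carboxylate, diastereomer mixture), to be aromatised afterwards.
- In favour: six-membered closure between two monosubstituted alkenes is among the most dependable metathesis events and tolerates ketone, ester and silyl ether. On reliability of the ring-forming event this alternative is the better one, since the chosen cycloaddition extends known chemistry to an untried 2π partner.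
- Against: A2 lies two hydrogens below the catechol, so aromatisation is a dehydrogenation. The enol of A2 can instead aromatise without oxidant by 1,4-elimination of the C3 silyloxy group with a C6 hydrogen, which would give salicylate A3 (tetracosyl 2-hydroxybenzoate) and lose the oxygen the route is meant to install. A1 is costly to reach (β-keto ester assembly, C-allylation, an epimerisable C2, an allylic silyl ether that can move into conjugation), and two stereocentres are made only to be erased.
- Comparison: on structure the plans are equal, since both build ring A from non-aromatic pieces with unambiguous placement of the substituents. On mechanism the chosen plan reaches the arene level by extrusion of CO2 and a silanol, where this one needs a selective oxidation competing with an easy elimination. On step economy roughly seven or more operations stand against three.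

**Alternative 2:** The cut is the C3–O bond of ring A, made on an intact benzoate. Salicylate A3 would be converted into the silanol ether A4 (tetracosyl 2-{[di-tert-butyl(hydroxy)silyl]oxy}benzoate), and A4 oxidised with Pd(OPiv)2 and PhI(OAc)2. The sequence is silanol-directed palladation of C3–H by divalent palladium, oxidation to a tetravalent palladium species, and C–O bond formation. It ends in the cyclic silylene-protected catechol A5 (tetracosyl 2,2-di-tert-butyl-1,3,2-benzodioxasilole-4-carboxylate), which fluoride would open to the catechol.
- In favour: the ring and ester come from A3, one esterification away from a commodity acid. C3 is the only open position ortho to the C2 oxygen, so the site is fixed by structure; on regiochemical certainty the two plans are equal. The oxygenation is an established reaction type for phenols, so on precedent for the key bond formation this alternative is the better one.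
- Against: the bulky silanol must be installed on a hydroxyl that is hydrogen-bonded to and flanked by the ester, probably in two operations. The ester deactivates the ring towards electrophilic palladation. The step uses a palladium catalyst and a stoichiometric hypervalent iodine oxidant at about 100 °C, with C–H acetoxylation as a conceivable side path.
- Comparison: on structure it functionalises an existing arene and is conceptually simpler. On mechanism it depends on a directing group that must be added and removed, whereas the chosen plan brings its masking groups in with the reagent. On step economy four to five operations stand against three, at higher reagent cost.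

**Alternative 3:** The cut removes the bond from C1 of ring A to the carbonyl carbon and the bond from that carbon to the alkoxy oxygen. Aryl bromide A6 (1,2-bis(benzyloxy)-3-bromobenzene), carbon monoxide A7 and alcohol 2 would be joined under Pd(OAc)2 and Xantphos with triethylamine. The sequence is oxidative addition of A6 to zerovalent palladium, insertion of A7 to an acyl complex of divalent palladium, and alcoholysis by 2 to give A8 (tetracosyl 2,3-bis(benzyloxy)benzoate). Hydrogenolysis over Pd/C would then free the catechol without touching the ester.
- In favour: the mechanism is well understood, the catalyst system works at atmospheric pressure, the chain is attached in the bond-forming step, and the benzyl ethers make every intermediate stable and chromatographable. On reliability of the key step this alternative is the better one, and on step economy it is equal (benzylation, carbonylation, hydrogenolysis).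
- Against: A7 is a toxic gas needing dedicated equipment. Alkoxycarbonylation normally uses excess alcohol, whereas waxy 2 would be used near stoichiometrically, which slows capture of the acyl complex. A6 is not a commodity and must be prepared first.
- Comparison: on structure it decorates a ring that already holds both oxygens; since that ring is also accessible with C1 already carboxylated, the catalytic C–C bond formation offers little over plain ester formation (see the fallback to step 2). On mechanism a catalytic coupling with a gas stands against a metal-free thermal cascade releasing only CO2 and a silanol. The chosen plan is kept for how it assembles the substitution pattern, not because it is the safer chemistry.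

Key step: step 2

Assumption: 1, 2 and 4 are taken as purchasable; 1 would otherwise be available in two steps from dimethyl malonate and 1,1,3,3-tetramethoxypropane.

## Route

Step 1
Reactants: 1 methyl 2-oxo-2H-pyran-3-carboxylate; 2 1-tetracosanol
Product: 3 tetracosyl 2-oxo-2H-pyran-3-carboxylate
Conditions: 1 (1.5 equiv), Bu2SnO (10 mol%), PhMe, reflux, 5 Å MS (Soxhlet), Ar
Reagents that add atoms: none
Why: Transesterification through the tin alkoxide formed from Bu2SnO and 2, pulled to completion by trapping methanol; the same neutral catalysis attaches fatty alcohols to acrylate-type Michael acceptors, so addition at C6 should not compete, and attack at the lactone carbonyl is self-correcting because the opened dienol recloses to a pyranone. Excess 1 ensures no 2 remains, and 3 is freed from 1 by recrystallisation from acetone.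

Step 2
Reactants: 3 tetracosyl 2-oxo-2H-pyran-3-carboxylate; 4 tris(trimethylsiloxy)ethylene
Product: 7 tetracosyl 2,3-bis(trimethylsilyloxy)benzoate, via bridged lactone cycloadduct 5 (not isolated), via cyclohexadiene silyl ketal 6 (not isolated)
Conditions: 4 (3 equiv), dry PhMe, sealed tube, 120 °C, Ar; then evaporation
Reagents that add atoms: none
Why: Proposed new method: the diene C3=C4–C5=C6 of 3 (pyranone numbering), made electron-poor by the lactone carbonyl and the C3 ester, should add electron-rich alkene 4 in a [4+2] cycloaddition with inverse electron demand, concerted and asynchronous or stepwise (CH(OSiMe3) carbon to C6, then closure of the malonate-type carbanion at C3 onto the bis(silyloxy)carbenium carbon), to give bridged lactone 5; the closest known reaction type is the thermal addition of dialkyl ketene acetals such as 1,1-dimethoxyethylene to 3-alkoxycarbonyl-2-pyranones, which gives salicylate ethers after loss of CO2 and an alcohol, and the new element is a silylated 2π partner oxygenated on both carbons. Ring A is closed by intermolecular [4+2] annulation, its C1–C2 and C3–C4 bonds (arene numbering) forming in the same operation. Retro-[4+2] cleavage of 5 expels CO2 and leaves diene 6, whose C2 silyl ketal should ionise readily to an oxygen-stabilised, arenium-like cation that loses the C3 proton, a 1,2-elimination of Me3SiOH giving arene 7. No stereocentre needs control: the three of 5 and the one of 6 are transient and vanish on aromatisation, so endo/exo and facial selectivity have no consequence. The orientation of addition is expected from polarity but is not required, because both carbons of 4 carry oxygen and the reverse adduct would lose Me3SiOH across the same C2–C3 bond to the same 7. The selectivity that is needed is chemoselectivity: ring closure must win over silyl transfer within the dipolar intermediate (open-chain Mukaiyama–Michael outcome) and 4 must survive, which is why an apolar solvent, no Lewis acid, excess 4 and 3 free of 2 are chosen. Partial loss of silyl groups from 7 through the silanol set free is harmless because step 3 removes them all, so crude 7 is carried on.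

Step 3
Reactants: 7 tetracosyl 2,3-bis(trimethylsilyloxy)benzoate
Product: 8 Gentiside K (tetracosyl 2,3-dihydroxybenzoate)
Conditions: 1 M aq HCl, THF, 25 °C, Ar
Reagents that add atoms: none
Why: Acid-catalysed hydrolysis of aryl trimethylsilyl ethers (protonation at oxygen, attack of water at silicon) should be complete within minutes under conditions where a primary alkyl benzoate is inert; excluding alcohols, base and air avoids ester exchange and oxidation of the catechol.

## Compound list

1 | methyl 2-oxo-2H-pyran-3-carboxylate | COC(=O)C1=CC=COC1=O | starting material
2 | 1-tetracosanol | CCCCCCCCCCCCCCCCCCCCCCCCO | starting material
3 | tetracosyl 2-oxo-2H-pyran-3-carboxylate | CCCCCCCCCCCCCCCCCCCCCCCCOC(=O)C1=CC=COC1=O | intermediate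
4 | tris(trimethylsiloxy)ethylene | C[Si](C)(C)OC=C(O[Si](C)(C)C)O[Si](C)(C)C | starting material
5 | tetracosyl 3-oxo-7,8,8-tris(trimethylsilyloxy)-2-oxabicyclo[2.2.2]oct-5-ene-4-carboxylate (bridged lactone cycloadduct; racemic endo/exo mixture, stereocentres transient) | CCCCCCCCCCCCCCCCCCCCCCCCOC(=O)C12C=CC(OC1=O)C(O[Si](C)(C)C)C2(O[Si](C)(C)C)O[Si](C)(C)C | intermediate
6 | tetracosyl 5,6,6-tris(trimethylsilyloxy)cyclohexa-1,3-diene-1-carboxylate (cyclohexadiene silyl ketal; racemic, stereocentre transient) | CCCCCCCCCCCCCCCCCCCCCCCCOC(=O)C1=CC=CC(O[Si](C)(C)C)C1(O[Si](C)(C)C)O[Si](C)(C)C | intermediate
7 | tetracosyl 2,3-bis(trimethylsilyloxy)benzoate | CCCCCCCCCCCCCCCCCCCCCCCCOC(=O)c1cccc(O[Si](C)(C)C)c1O[Si](C)(C)C | intermediate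
8 | Gentiside K (tetracosyl 2,3-dihydroxybenzoate) | CCCCCCCCCCCCCCCCCCCCCCCCOC(=O)c1cccc(O)c1O | target

## Step count and least certain steps

Total step count: 3. Longest linear sequence: 3 steps (1 or 2 to 3 to 7 to 8).

**Step 2 (key step, proposed new method).** The most likely failure is interception of the dipolar first adduct by silyl transfer from the carbenium end to the pyranone enolate oxygen, giving no ring closure. A second failure is consumption of 4 by protodesilylation through the silanol and water that build up during the reaction. Both follow from 4 being a silyl ketene acetal and not a dialkyl one. The fallback uses known chemistry and gives up the ring construction. It sets out from 2, which is converted with 48% aqueous HBr and catalytic H2SO4 at 100 °C into 1-bromotetracosane F1. The carboxylate of purchased 2,3-dihydroxybenzoic acid F2 is then alkylated with F1 (KHCO3, DMF, 70 °C); bicarbonate deprotonates only the carboxylic acid, so the phenols should stay unalkylated. This comes back to the route at 8.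

**Step 1.** The most likely failure is incomplete alkoxy exchange, an equilibrium on a conjugated ester that depends on methanol removal. Slow degradation of the pyranone by alcohol addition at C6 at reflux may accompany it, and residual 2 would then destroy 4 in step 2. The fallback sets out from 1, which is hydrolysed in hot aqueous acid (6 M HCl, AcOH, 90 °C; base is excluded because hydroxide opens the ring) to 2-oxo-2H-pyran-3-carboxylic acid F3. Oxalyl chloride and catalytic DMF in CH2Cl2 convert F3 into 2-oxo-2H-pyran-3-carbonyl chloride F4, which acylates 2 in toluene at 70 °C without amine base, the HCl being swept out with argon. This comes back at 3.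

**Step 3.** The Si–O cleavage itself is unlikely to fail. The likely problems are air oxidation of the liberated catechol during isolation and difficult separation of waxy 8 from silicon residues and hydrolysed excess 4 carried over from step 2. The fallback sets out from crude 7, which is converted by silyl-to-acetyl exchange (Ac2O, pyridine, catalytic AcOH and DMAP) into tetracosyl 2,3-diacetoxybenzoate F5, an air-stable solid that can be recrystallised. The two aryl acetates are then cleaved chemoselectively with hydrazine hydrate in THF at 0 °C under argon, the alkyl benzoate being far less reactive. This comes back at 8.

## Further compounds

F1 | step 2 | 1-bromotetracosane | CCCCCCCCCCCCCCCCCCCCCCCCBr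
F2 | step 2 | 2,3-dihydroxybenzoic acid (purchased) | OC(=O)c1cccc(O)c1O
F3 | step 1 | 2-oxo-2H-pyran-3-carboxylic acid | OC(=O)C1=CC=COC1=O
F4 | step 1 | 2-oxo-2H-pyran-3-carbonyl chloride | ClC(=O)C1=CC=COC1=O
F5 | step 3 | tetracosyl 2,3-diacetoxybenzoate | CCCCCCCCCCCCCCCCCCCCCCCCOC(=O)c1cccc(OC(C)=O)c1OC(C)=O
A1 | alternative 1 | tetracosyl 2-allyl-4-[(tert-butyldimethylsilyl)oxy]-3-oxohex-5-enoate (diastereomer mixture) | CCCCCCCCCCCCCCCCCCCCCCCCOC(=O)C(CC=C)C(=O)C(O[Si](C)(C)C(C)(C)C)C=C
A2 | alternative 1 | tetracosyl 3-[(tert-butyldimethylsilyl)oxy]-2-oxocyclohex-4-ene-1-carboxylate (diastereomer mixture) | CCCCCCCCCCCCCCCCCCCCCCCCOC(=O)C1CC=CC(O[Si](C)(C)C(C)(C)C)C1=O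
A3 | alternative 1 | tetracosyl 2-hydroxybenzoate | CCCCCCCCCCCCCCCCCCCCCCCCOC(=O)c1ccccc1O
A4 | alternative 2 | tetracosyl 2-{[di-tert-butyl(hydroxy)silyl]oxy}benzoate | CCCCCCCCCCCCCCCCCCCCCCCCOC(=O)c1ccccc1O[Si](O)(C(C)(C)C)C(C)(C)C
A5 | alternative 2 | tetracosyl 2,2-di-tert-butyl-1,3,2-benzodioxasilole-4-carboxylate | CCCCCCCCCCCCCCCCCCCCCCCCOC(=O)c1cccc2O[Si](C(C)(C)C)(C(C)(C)C)Oc12
A6 | alternative 3 | 1,2-bis(benzyloxy)-3-bromobenzene | Brc1cccc(OCc2ccccc2)c1OCc1ccccc1
A7 | alternative 3 | carbon monoxide | [C-]#[O+]
A8 | alternative 3 | tetracosyl 2,3-bis(benzyloxy)benzoate | CCCCCCCCCCCCCCCCCCCCCCCCOC(=O)c1cccc(OCc2ccccc2)c1OCc1ccccc1
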